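**Retrosynthetic overview**

1. Number the lactone O1, C2 (C=O), C3 (=CH2), C4 (CO2H), C5 (chain). C4 is bonded to two oxygenated carbons (C5 and the carboxyl carbon) and to the C3–C2 acyl arm; a furan C4, flanked by C3 and C5, acquires exactly this pattern when an alkoxycarbonyl carbene adds across C4=C5, and the route rests on that mapping.
2. Late disconnections: the O-acetyl group (put on last, because the magnesium methoxide-type carboxylation reagent would cleave a primary acetate), the exocyclic C3=CH2 (carboxylation, then decarboxylative Mannich methylenation), CO2H from CHO, and the C13 chain from a C5 allyl group by cross-metathesis with dodec-11-en-1-ol and hydrogenation.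
3. The γ-lactone, the only ring of the target, comes from retro-aldol opening of a donor–acceptor cyclopropanol followed by lactonisation of the C5 carbinol (set by Sakurai allylation) onto the ethyl ester.
4. Ring order: a cyclopropane is fused to the dihydrofuran by copper–bis(oxazoline) cyclopropanation of methyl 2-furoate (step 1), the dihydrofuran is cleaved by ozonolysis (step 2), and the cyclopropane is cleaved as the lactone closes (step 4).

Key step: step 1

Assumption: the (4R,4'R)-isopropyl bis(oxazoline) ligand is taken to direct the carbene to the furan face that gives (1R,5R,6R)-3; if the sense of induction proves opposite, the (4S,4'S) ligand is used and nothing else changes.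

**Route**

Step 1
Reactants: 1 methyl 2-furoate; 2 ethyl diazoacetate
Product: 3 6-ethyl 3-methyl (1R,5R,6R)-2-oxabicyclo[3.1.0]hex-3-ene-3,6-dicarboxylate (exo ester)
Conditions: Cu(OTf)2 (1 mol%), 2,2'-(propane-2,2-diyl)bis[(4R)-4-isopropyl-4,5-dihydrooxazole] (1.3 mol%), PhNHNH2 (1 mol%), CH2Cl2, 0 °C, slow addition of 2 (2.5 equiv); recrystallisation
Reagents that add atoms: none
Why: Phenylhydrazine reduces Cu(OTf)2 to the monovalent copper–bis(oxazoline) complex, which takes N2 out of 2 to give an electrophilic copper carbene that adds across the C4=C5 bond of 1 in a concerted, asynchronous [2+1] step. The closest known reaction type is the copper–bis(oxazoline) asymmetric cyclopropanation of enol ethers and furan-2-carboxylates with diazoacetates. The three-membered ring closes by direct carbene transfer without an open-chain intermediate; the carbene C–furan C4 bond is kept as target C3–C4, and the carbene C–furan C5 bond is sacrificial. Bicyclic C1 and C5 are cis because the addition is suprafacial, C6 is exo because the ester points away from the dihydrofuran ring during approach, and the absolute configuration follows from the C2-symmetric ligand, whose isopropyl groups shield one face of the carbene. The step needs regioselectivity, which the 2-ester secures by deactivating and hindering the C2=C3 bond; it also needs to stop at mono-addition, which it should because the remaining alkene is a push–pull alkoxyacrylate. Slow addition of 2 suppresses carbene dimerisation, and the 3-ester stabilises the adduct against electrocyclic unravelling to a dienal; recrystallisation of 3 should raise the enantiomeric purity if needed.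

Step 2
Reactants: 3 6-ethyl 3-methyl (1R,5R,6R)-2-oxabicyclo[3.1.0]hex-3-ene-3,6-dicarboxylate
Product: 5 ethyl (1R,2R,3R)-2-formyl-3-[(2-methoxy-2-oxoacetyl)oxy]cyclopropane-1-carboxylate, via secondary ozonide 4 (not isolated)
Conditions: O3, CH2Cl2, −78 °C; then Me2S, −78 °C to rt
Reagents that add atoms: ozone, [O-][O+]=O
Why: Ozonolysis with reductive work-up cleaves the only C=C bond, so that bicyclic C3 becomes the oxalate carbonyl on the cyclopropanol oxygen and bicyclic C4 the formyl group, while the three cyclopropane stereocentres are untouched and the electron-poor oxalate keeps the donor–acceptor cyclopropane closed.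

Step 3
Reactants: 5 ethyl (1R,2R,3R)-2-formyl-3-[(2-methoxy-2-oxoacetyl)oxy]cyclopropane-1-carboxylate; 6 allyltrimethylsilane
Product: 7 ethyl (1R,2S,3R)-2-[(1R)-1-hydroxybut-3-en-1-yl]-3-[(2-methoxy-2-oxoacetyl)oxy]cyclopropane-1-carboxylate
Conditions: BF3·OEt2 (1.1 equiv), CH2Cl2, −78 °C
Reagents that add atoms: none
Why: In this Hosomi–Sakurai allylation the BF3-activated aldehyde should react through its bisected conformer with the silane approaching anti to the ring bond that leads to the oxalyloxy-bearing carbon (Felkin–Anh control by the adjacent cyclopropane stereocentre), which sets the (R)-carbinol that becomes C5 trans to C4, and the deactivated cyclopropane and both esters tolerate the Lewis acid at −78 °C.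

Step 4
Reactants: 7 ethyl (1R,2S,3R)-2-[(1R)-1-hydroxybut-3-en-1-yl]-3-[(2-methoxy-2-oxoacetyl)oxy]cyclopropane-1-carboxylate
Product: 10 (2R,3S)-5-oxo-2-(prop-2-en-1-yl)oxolane-3-carbaldehyde, via cyclopropanol 8 (not isolated), via open-chain hydroxy aldehyde ester 9 (not isolated)
Conditions: Ba(OH)2·8H2O (1 equiv), MeOH, 0 °C
Reagents that add atoms: none
Why: Hydroxide removes the oxalate, the freed cyclopropanolate opens by retro-aldol cleavage of the bond to the ester-bearing carbon (donor–acceptor cyclopropane ring opening), and the carbinol oxygen then lactonises onto the ethyl ester in a 5-exo-trig closure; both stereocentres are carried over unchanged and the 2,3-trans lactone is also the thermodynamically preferred epimer at the carbon next to the aldehyde.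

Step 5
Reactants: 10 (2R,3S)-5-oxo-2-(prop-2-en-1-yl)oxolane-3-carbaldehyde; 11 dodec-11-en-1-ol
Product: 12 (2R,3S)-2-[(2E)-13-hydroxytridec-2-en-1-yl]-5-oxooxolane-3-carbaldehyde (E/Z mixture, E expected to predominate)
Conditions: second-generation Grubbs catalyst RuCl2(=CHPh)(H2IMes)(PCy3) (5 mol%), 11 (3 equiv), CH2Cl2, 40 °C
Reagents that add atoms: none
Why: Olefin cross-metathesis between two unhindered terminal alkenes is driven by loss of ethene, the excess of 11 favours the cross product over the dimer of 10, the ruthenium carbene tolerates the aldehyde, lactone and free alcohol, and the alkene geometry is irrelevant because the double bond is hydrogenated next.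

Step 6
Reactants: 12 (2R,3S)-2-[(2E)-13-hydroxytridec-2-en-1-yl]-5-oxooxolane-3-carbaldehyde
Product: 13 (2R,3S)-2-(13-hydroxytridecyl)-5-oxooxolane-3-carbaldehyde
Conditions: H2 (1 atm), palladium on carbon (Pd/C, 10 wt%), EtOAc, rt
Reagents that add atoms: none
Why: Heterogeneous catalytic hydrogenation saturates the unhindered disubstituted alkene much faster than it touches an aliphatic aldehyde or a lactone in a neutral aprotic solvent, and no stereocentre is involved.

Step 7
Reactants: 13 (2R,3S)-2-(13-hydroxytridecyl)-5-oxooxolane-3-carbaldehyde
Product: 14 (2R,3S)-2-(13-hydroxytridecyl)-5-oxooxolane-3-carboxylic acid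
Conditions: NaClO2, NaH2PO4, 2-methyl-2-butene, t-BuOH/H2O, rt
Reagents that add atoms: sodium chlorite, [Na+].[O-]Cl=O
Why: The Pinnick oxidation converts the aldehyde to the acid with chlorous acid under buffered, weakly acidic conditions that do not epimerise the α-carbon or oxidise the primary alcohol, and the alkene scavenger removes the hypochlorous acid formed.

Step 8
Reactants: 14 (2R,3S)-2-(13-hydroxytridecyl)-5-oxooxolane-3-carboxylic acid
Product: 15 (2R,3S)-2-(13-hydroxytridecyl)-5-oxooxolane-3,4-dicarboxylic acid (mixture of epimers at C4)
Conditions: methoxymagnesium methyl carbonate MeOMgOCO2Me (2 M in DMF, excess), 135 °C; then cold aq. HCl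
Reagents that add atoms: methoxymagnesium methyl carbonate, CO[Mg]OC(=O)OC
Why: In this Stiles carboxylation the lactone α-carbon is carboxylated and held as a magnesium chelate of the resulting malonate half-lactone, which pulls the equilibrium forward, while the ring carboxylate shields its own α-hydrogen from deprotonation, the free alcohol is only reversibly carbonated, and the new C4 centre is of no consequence because it becomes sp2 in the next step.

Step 9
Reactants: 15 (2R,3S)-2-(13-hydroxytridecyl)-5-oxooxolane-3,4-dicarboxylic acid
Product: 17 (2R,3S)-2-(13-hydroxytridecyl)-4-methylidene-5-oxooxolane-3-carboxylic acid, via Mannich base 16 (not isolated)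
Conditions: aq. HCHO (37%), PhNHMe, NaOAc, AcOH, rt
Reagents that add atoms: formaldehyde, C=O
Why: In this decarboxylative Mannich methylenation the iminium ion from formaldehyde and N-methylaniline alkylates the malonic carbon and the adduct then loses CO2 and the amine to give the exocyclic alkene, only the carboxyl group geminal to the aminomethyl group being lost, and the buffered acidic medium at room temperature should avoid both epimerisation at C3 and migration of the alkene into the ring.

Step 10
Reactants: 17 (2R,3S)-2-(13-hydroxytridecyl)-4-methylidene-5-oxooxolane-3-carboxylic acid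
Product: 18 (2R,3S)-2-[13-(acetyloxy)tridecyl]-4-methylidene-5-oxooxolane-3-carboxylic acid (target)
Conditions: vinyl acetate (excess), immobilised Candida antarctica lipase B, t-BuOMe, 30 °C
Reagents that add atoms: vinyl acetate, C=COC(C)=O
Why: Lipase-catalysed transesterification with an enol ester acetylates the unhindered primary alcohol irreversibly (the vinyl alcohol released tautomerises to acetaldehyde), the α-branched ring carboxylic acid is neither an acyl acceptor nor a good acyl donor for the enzyme, and the neutral base-free medium protects the α-methylene lactone from conjugate addition and from isomerisation to the endocyclic butenolide.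

**Compound list**

1 | methyl furan-2-carboxylate (methyl 2-furoate) | COC(=O)c1ccco1 | starting material
2 | ethyl diazoacetate | CCOC(=O)C=[N+]=[N-] | starting material
3 | 6-ethyl 3-methyl (1R,5R,6R)-2-oxabicyclo[3.1.0]hex-3-ene-3,6-dicarboxylate | COC(=O)C1=C[C@@H]2[C@@H](C(=O)OCC)[C@@H]2O1 | intermediate
4 | secondary ozonide of 3 (1,2,4-trioxolane across former C3 and C4, diastereomer mixture at the two new acetal carbons; not isolated) | COC(=O)C12OC(OO1)[C@@H]1[C@@H](C(=O)OCC)[C@@H]1O2 | intermediate
5 | ethyl (1R,2R,3R)-2-formyl-3-[(2-methoxy-2-oxoacetyl)oxy]cyclopropane-1-carboxylate | O=C[C@@H]1[C@@H](C(=O)OCC)[C@@H]1OC(=O)C(=O)OC | intermediate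
6 | allyltrimethylsilane | C=CC[Si](C)(C)C | starting material
7 | ethyl (1R,2S,3R)-2-[(1R)-1-hydroxybut-3-en-1-yl]-3-[(2-methoxy-2-oxoacetyl)oxy]cyclopropane-1-carboxylate | C=CC[C@@H](O)[C@@H]1[C@@H](C(=O)OCC)[C@@H]1OC(=O)C(=O)OC | intermediate
8 | ethyl (1R,2R,3S)-2-hydroxy-3-[(1R)-1-hydroxybut-3-en-1-yl]cyclopropane-1-carboxylate (cyclopropanol, not isolated) | C=CC[C@@H](O)[C@@H]1[C@@H](C(=O)OCC)[C@@H]1O | intermediate
9 | ethyl (3S,4R)-3-formyl-4-hydroxyhept-6-enoate (not isolated) | C=CC[C@@H](O)[C@@H](C=O)CC(=O)OCC | intermediate
10 | (2R,3S)-5-oxo-2-(prop-2-en-1-yl)oxolane-3-carbaldehyde | C=CC[C@H]1OC(=O)C[C@@H]1C=O | intermediate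
11 | dodec-11-en-1-ol | C=CCCCCCCCCCCO | starting material
12 | (2R,3S)-2-[(2E)-13-hydroxytridec-2-en-1-yl]-5-oxooxolane-3-carbaldehyde (E isomer drawn; E/Z mixture carried on) | OCCCCCCCCCC/C=C/C[C@H]1OC(=O)C[C@@H]1C=O | intermediate
13 | (2R,3S)-2-(13-hydroxytridecyl)-5-oxooxolane-3-carbaldehyde | OCCCCCCCCCCCCC[C@H]1OC(=O)C[C@@H]1C=O | intermediate
14 | (2R,3S)-2-(13-hydroxytridecyl)-5-oxooxolane-3-carboxylic acid | OCCCCCCCCCCCCC[C@H]1OC(=O)C[C@@H]1C(=O)O | intermediate
15 | (2R,3S)-2-(13-hydroxytridecyl)-5-oxooxolane-3,4-dicarboxylic acid (C4 epimers) | OCCCCCCCCCCCCC[C@H]1OC(=O)C(C(=O)O)[C@@H]1C(=O)O | intermediate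
16 | (2R,3S)-2-(13-hydroxytridecyl)-4-{[methyl(phenyl)amino]methyl}-5-oxooxolane-3,4-dicarboxylic acid (Mannich base, not isolated) | OCCCCCCCCCCCCC[C@H]1OC(=O)C(CN(C)c2ccccc2)(C(=O)O)[C@@H]1C(=O)O | intermediate
17 | (2R,3S)-2-(13-hydroxytridecyl)-4-methylidene-5-oxooxolane-3-carboxylic acid | C=C1C(=O)O[C@H](CCCCCCCCCCCCCO)[C@H]1C(=O)O | intermediate
18 | (2R,3S)-2-[13-(acetyloxy)tridecyl]-4-methylidene-5-oxooxolane-3-carboxylic acid | C=C1C(=O)O[C@H](CCCCCCCCCCCCCOC(C)=O)[C@H]1C(=O)O | target

**Step count**

Total steps: 10. Longest linear sequence: 10 steps (from 1 and 2 to 18; 6 and 11 are bought).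

**Steps most likely to fail, with fallbacks**

Step 1. The risks are insufficient discrimination between the two furan faces by the ligand, carbene dimerisation outrunning cyclopropanation, and low conversion of the deactivated furan. The fallback gives up catalyst control and resolves instead. It sets out from 1 and 2: slow addition of 2 to 1 with Rh2(OAc)4 (0.5 mol%) in CH2Cl2 at rt should give the racemic exo adduct, that is 3 together with its antipode 6-ethyl 3-methyl (1S,5S,6S)-2-oxabicyclo[3.1.0]hex-3-ene-3,6-dicarboxylate F1. The two are separated by preparative chromatography on a cellulose tris(3,5-dimethylphenylcarbamate) stationary phase, and the route is rejoined at 3.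

Step 8. The risks are incomplete carboxylation and thermal degradation at 135 °C: lactone opening by β-elimination, epimerisation at the carboxyl-bearing carbon, or premature decarboxylation during the acid work-up. The fallback replaces carboxylation by direct aminomethylation of the lactone enolate, the kind of carboxylate-enolate that is known to alkylate cleanly at this carbon in paraconic acids. It sets out from 14: NaN(SiMe3)2 (3.3 equiv) in THF at −78 °C, then dimethylmethylideneammonium iodide (Me2N=CH2+ I−) and aqueous work-up, should give the Mannich base (2R,3S)-4-[(dimethylamino)methyl]-2-(13-hydroxytridecyl)-5-oxooxolane-3-carboxylic acid F2. MeI in MeOH converts it into the trimethylammonium iodide F3, and aqueous NaHCO3/EtOAc eliminates trimethylamine. The route is rejoined at 17, so 15 and 16 are bypassed.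

Step 10. The risks are sluggish acylation of the substrate by the enzyme and competing enzyme-mediated esterification between the acid of one molecule and the alcohol of another. The fallback is stoichiometric, base-free peracylation followed by selective hydrolysis. It sets out from 17: acetyl chloride (excess) in CH2Cl2 at 0 °C to rt should acetylate the alcohol and convert the acid into the mixed anhydride acetic (2R,3S)-2-[13-(acetyloxy)tridecyl]-4-methylidene-5-oxooxolane-3-carboxylic anhydride F4. Stirring with aqueous THF hydrolyses only the anhydride, and the route is rejoined at 18.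

**Further compounds**

F1 | step 1 | 6-ethyl 3-methyl (1S,5S,6S)-2-oxabicyclo[3.1.0]hex-3-ene-3,6-dicarboxylate | COC(=O)C1=C[C@H]2[C@H](C(=O)OCC)[C@H]2O1
F2 | step 8 | (2R,3S)-4-[(dimethylamino)methyl]-2-(13-hydroxytridecyl)-5-oxooxolane-3-carboxylic acid (C4 configuration not defined) | CN(C)CC1C(=O)O[C@H](CCCCCCCCCCCCCO)[C@H]1C(=O)O
F3 | step 8 | {[(4S,5R)-4-carboxy-5-(13-hydroxytridecyl)-2-oxooxolan-3-yl]methyl}trimethylammonium iodide | C[N+](C)(C)CC1C(=O)O[C@H](CCCCCCCCCCCCCO)[C@H]1C(=O)O.[I-]
F4 | step 10 | acetic (2R,3S)-2-[13-(acetyloxy)tridecyl]-4-methylidene-5-oxooxolane-3-carboxylic anhydride | C=C1C(=O)O[C@H](CCCCCCCCCCCCCOC(C)=O)[C@H]1C(=O)OC(C)=O
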